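**Plan**
Numbering used throughout: lactone carbonyl = C1, chain carbons C2 to C32, ring oxygen on C32; the target is one 33-membered ring without a stereocenter.
Retrosynthesis cuts, in this order: the ring bond C2–C3 (after a temporary phenylthio group is placed on C2), the ester bond O–C32, and the central C17–C18 bond of the C3–C32 chain, which leads back to two molecules of 16-bromohexadecanoic acid and to (phenylthio)acetic acid.
Forward: Kolbe dimerisation joins the C30 chain; one end is esterified with the two-carbon unit C1–C2; the only ring is then closed by carbon–carbon bond formation from C2 to C3; the sulfur helper is removed last.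
Feature that makes the ring closure possible: the C2 methylene beside the lactone carbonyl C1 is the only carbon of the 33-membered ring that can carry an enolate, and its neighbour C3 is an unbranched primary carbon open to SN2 attack in a strain-free ring.
Stereochemistry: the target is achiral; the one stereocenter on the way (C2 of the phenylthio lactone) is racemic and is erased in the last step.

Key step: step 3

Remark on the structure: the SMILES is read as the unsubstituted 33-membered lactone of 32-hydroxydotriacontanoic acid (32 carbon atoms, C32H62O2).

**Step 1**
Reactants: 1 16-bromohexadecanoic acid (two molecules)
Product: 2 1,30-dibromotriacontane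
Conditions: NaOMe (0.05 equiv), MeOH, Pt anode and Pt cathode, constant current, 50 °C
Reagents that add atoms: none
Why: Kolbe electrolysis, in which anodic one-electron oxidation of the carboxylate of 1, loss of CO2 and combination of two 15-bromopentadecyl radicals at the platinum surface should form the C17–C18 bond, a coupling that tolerates a remote primary C–Br bond.

**Step 2**
Reactants: 2 1,30-dibromotriacontane (3 equiv), 3 2-(phenylsulfanyl)acetic acid
Product: 5 30-bromotriacontyl 2-(phenylsulfanyl)acetate, via cesium 2-(phenylsulfanyl)acetate 4 (not isolated)
Conditions: Cs2CO3 (0.5 equiv per 3), DMF/THF, 60 °C; excess 2 recovered by chromatography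
Reagents that add atoms: none
Why: Carboxylate O-alkylation (SN2) of the cesium salt at a primary bromide should form the O–C32 ester bond, with the threefold excess of the symmetrical dibromide making single substitution the statistically dominant outcome, while the thioether sulfur and the C2 methylene stay untouched under carbonate conditions.

**Step 3**
Reactants: 5 30-bromotriacontyl 2-(phenylsulfanyl)acetate
Product: 7 2-(phenylsulfanyl)dotriacontan-32-olide (racemic), via potassium enolate 6 (not isolated)
Conditions: KN(SiMe3)2 (1.2 equiv), THF, 40 °C, slow addition of 5 over 12 h (final 0.005 M); then aq NH4Cl
Reagents that add atoms: none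
Why: KN(SiMe3)2 removes a proton from the C2 methylene of 5, the only acidic site because it is flanked by the ester carbonyl C1 and the phenylthio group, and the potassium enolate 6 attacks the terminal CH2Br carbon (the future C3) in an intramolecular SN2 displacement that forms the C2–C3 bond. The closest known reaction type is the intramolecular C-alkylation of ω-haloalkyl (phenylthio)acetates to 2-phenylthio macrolides, an established macrolide ring closure that is here applied to a longer chain. The single ring, 33-membered, closes in the 33-exo-tet mode with the enolate double bond inside the forming ring (enolendo), which in a strain-free ring of this size is compatible with the preferred Z (s-trans) geometry of the ester. The new stereocenter at C2 arises as a racemate under no control, and none is needed because step 4 replaces the sulfur substituent by hydrogen. The step needs intramolecular over intermolecular alkylation, C- over O-alkylation and an enolate that neither self-condenses nor loses ketene: the first is secured by slow addition, which keeps the stationary concentration of 6 well below the effective molarity of the large ring, the second by the soft sulfur-substituted enolate carbon meeting a soft primary bromide, and the third by the stabilising phenylthio group, which is the reason for carrying this helper.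

**Step 4**
Reactants: 7 2-(phenylsulfanyl)dotriacontan-32-olide
Product: 8 dotriacontan-32-olide (oxacyclotritriacontan-2-one)
Conditions: Raney Ni (W-2, washed neutral), EtOH/THF, 50 °C
Reagents that add atoms: none
Why: Reductive desulfurization, in which hydrogenolysis of both C–S bonds on the hydrogen-laden nickel surface should replace the phenylthio helper at C2 by hydrogen and so erase the only stereocenter, while the saturated lactone offers no other reducible group.

**Compound list**
1 | 16-bromohexadecanoic acid | OC(=O)CCCCCCCCCCCCCCCBr | starting material
2 | 1,30-dibromotriacontane | BrCCCCCCCCCCCCCCCCCCCCCCCCCCCCCCBr | intermediate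
3 | 2-(phenylsulfanyl)acetic acid, also called (phenylthio)acetic acid | OC(=O)CSc1ccccc1 | starting material
4 | cesium 2-(phenylsulfanyl)acetate | [Cs+].[O-]C(=O)CSc1ccccc1 | intermediate (not isolated)
5 | 30-bromotriacontyl 2-(phenylsulfanyl)acetate | O=C(CSc1ccccc1)OCCCCCCCCCCCCCCCCCCCCCCCCCCCCCCBr | intermediate
6 | potassium enolate of 5 | [K+].[O-]C(=CSc1ccccc1)OCCCCCCCCCCCCCCCCCCCCCCCCCCCCCCBr | intermediate (not isolated)
7 | 2-(phenylsulfanyl)dotriacontan-32-olide, racemic; ring name 3-(phenylsulfanyl)oxacyclotritriacontan-2-one | O=C1C(Sc2ccccc2)CCCCCCCCCCCCCCCCCCCCCCCCCCCCCCO1 | intermediate
8 | dotriacontan-32-olide; ring name oxacyclotritriacontan-2-one | O=C1CCCCCCCCCCCCCCCCCCCCCCCCCCCCCCCO1 | target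

**Step count and risks**
Total steps: 4. Longest linear sequence: 4 (from 1).

Steps most likely to fail:

Step 3. Intermolecular alkylation may outrun ring closure if the stationary enolate concentration rises, leading to chain growth and cyclic dimers; the enolate of the product may also be alkylated by incoming bromide, and a slow displacement would give time for base-induced loss of ketene from the enolate. The fallback closes the ring at the other bond and sets out from 2 and 3. Compound 3 would be doubly deprotonated with LiN(i-Pr)2 (2.1 equiv) in THF/DMPU at 0 °C to the dilithium dianion of 2-(phenylsulfanyl)acetic acid F1, which would be C-alkylated by an excess of 2 to give, after acidic work-up, 32-bromo-2-(phenylsulfanyl)dotriacontanoic acid F2. Slow addition of F2 to Cs2CO3 in DMF at 70 °C would form cesium 32-bromo-2-(phenylsulfanyl)dotriacontanoate F3, whose carboxylate displaces the terminal bromide in an O-alkylative macrolactonization, a dependable closure for large rings. The fallback comes back to the route at 7; in it the C2–C3 bond is made between two molecules and the ring is closed at O–C32.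

Step 2. A second substitution at the far end and incomplete conversion of the poorly soluble dibromide may leave a mixture of three long-chain compounds of similar polarity. The fallback differentiates the chain ends by selective monobromination of a diol instead of by statistics and sets out from 2. KOAc in DMF at 100 °C would give triacontane-1,30-diyl diacetate F4, and methanolysis (K2CO3, MeOH/THF) would give triacontane-1,30-diol F5. Aqueous HBr (48%) in refluxing toluene should stop at 30-bromotriacontan-1-ol F6, because the bromo alcohol passes into the toluene phase, where its hydroxyl group is shielded from the acid. Acid-catalysed esterification of F6 with 3 (TsOH cat., toluene, reflux with water removal) comes back to the route at 5.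

Step 1. The poorly soluble C30 product may coat and passivate the anode, and further oxidation of the radical to a cation would divert material to methyl ethers and alkenes; esterification of the acid by methanol is a further drain. The fallback generates the same radical pair without an electrode and sets out from 1. Coupling of 1 with H2O2 (0.5 equiv) by DCC in Et2O/CH2Cl2 at 0 °C would give bis(16-bromohexadecanoyl) peroxide F7. Photolysis of F7 (254 nm) as a crystalline film at low temperature should expel two molecules of CO2 and join the two 15-bromopentadecyl radicals held side by side in the lattice. The fallback comes back to the route at 2.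

**Further compounds**
F1 | step 3 | dilithium dianion of 2-(phenylsulfanyl)acetic acid | [Li+].[Li+].[O-]C(=O)[CH-]Sc1ccccc1
F2 | step 3 | 32-bromo-2-(phenylsulfanyl)dotriacontanoic acid (racemic) | OC(=O)C(Sc1ccccc1)CCCCCCCCCCCCCCCCCCCCCCCCCCCCCCBr
F3 | step 3 | cesium 32-bromo-2-(phenylsulfanyl)dotriacontanoate | [Cs+].[O-]C(=O)C(Sc1ccccc1)CCCCCCCCCCCCCCCCCCCCCCCCCCCCCCBr
F4 | step 2 | triacontane-1,30-diyl diacetate | CC(=O)OCCCCCCCCCCCCCCCCCCCCCCCCCCCCCCOC(C)=O
F5 | step 2 | triacontane-1,30-diol | OCCCCCCCCCCCCCCCCCCCCCCCCCCCCCCO
F6 | step 2 | 30-bromotriacontan-1-ol | OCCCCCCCCCCCCCCCCCCCCCCCCCCCCCCBr
F7 | step 1 | bis(16-bromohexadecanoyl) peroxide | BrCCCCCCCCCCCCCCCC(=O)OOC(=O)CCCCCCCCCCCCCCCBr
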